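## Structural features

The chain is numbered C1 (lactone carbonyl), C2, C3 (enol carbon), C4 (CHMe), C5, C6 (C(OH)Me), C7 (ketone), C8, C9 (CHOMe), C10, C11 (CHOH), C12 (C(Me)–O), C13 (CHMe), C14, C15 (C–O of the lactone), C16. It is folded into a 2-oxabicyclo[2.2.2]octane (C10–C15, C16 and the ether oxygen between C12 and C16), a cyclopentane (C8, C9, C10, C15, C16), a γ-lactone (C1, C2, C16, C15, O) and a cyclooctane (C2–C8 plus C16). C16 is the hub: it is fully substituted, carries the ether oxygen, C15, C2 and C8, and belongs to all four ring systems; C15 and C12 are fully substituted as well. There are ten stereocentres, eight of them contiguous on the cage (C8–C13, C15, C16) and two (C4, C6) remote on the eight-membered ring. Fragile groups are the enolised β-keto lactone (C1–C3), the tertiary α-ketol (C6/C7) and the β-methoxy ketone C7–C8–C9, which can lose methanol and epimerise at C8. The real difficulty is the C8–C16 bond at the quaternary C16 together with closure of the cyclooctane. The key step exploits that the C3 and C7 carbonyls are 1,5-related through C2–C16–C8: the cyclooctane is the retro-aldol product of a cyclobutane C2–C3–C8–C16, so it can come from [2+2] union of a six-membered C3–C8 enol ether with the tetronate C2=C16 bond.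

## Logic of the disconnections

31 to 28: the C3–C8 bond is re-formed (aldol sense) and the three hydroxyls are masked, which leads through 30 and the cyclobutanol 29 to 28. The reason is the 1,5-dicarbonyl pattern named above. The gain is that the cyclooctane becomes a cyclohexanone fused to a cyclobutane. The forward step must cleave C3–C8 and not C2–C3, must not expel methanol from C9, and must ketonise C8 to the cis-fused 5/8 system.

28 to 27 (key): C8–C16 and C2–C3 are cut. Both bonds belong to one cyclobutane whose two π components, C8=C3 of a β-benzyloxy enone and C2=C16 of the tetronate, are held three atoms apart by C9, C10 and C15. The cyclopentane, the cyclobutane and the quaternary C16 vanish, and 27 is two ring systems of similar size joined only at C9. In one sentence: an intramolecular de Mayo reaction between a cyclohexane-1,3-dione enol ether and the tetronate double bond of 27 builds the cyclopentane and, after fragmentation, the cyclooctane. The forward step needs the straight regiochemistry and attack on the C10 face of the tetronate.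

27 to 24 (through 26 and 25): the O–CH3 bond and the C9–H bond are cut. The C9 configuration is best set by hydride delivery to a C9 ketone, because only one trajectory at C9 is open on the cage. The gain is that C9 becomes a plain carbinol of either configuration. The demand is 1,2-reduction of C9=O in the presence of the vinylogous ester.

24 to 14 and 22 (through 23): C8–C9 is cut, the only bond joining cage and carbocycle. This gives a convergent union of a C9 aldehyde with a C8 vinyl metal. The demand is a metalated vinylogous ester that adds faster than it enolises the hindered aldehyde.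

22 to 18 (through 21, 20, 19): C8–I, the C4 configuration, O–Si and O–benzyl are removed in turn. The gain is a simple 1,3-dione. The demands are benzylation on the oxygen next to C4 and thermodynamic control at C4.

18 to 15 and 16 (through 17): C5–C6 and C7–C8 are cut (Michael, then Claisen). C6 comes from (R)-lactic acid through its dioxolanone, so the quaternary carbinol is bought. The demand is 1,4-addition of a hindered enolate.

14 to 12 (through 13): oxidation level at C9 and the C11 silyl ether; no skeletal change.

12 to 10 (through 11): the O–C12 ether bond and the C2–C16 bond are cut. Dieckmann closure of an acetate on the lactone carbonyl makes the tetronic acid and frees C9–OH; the tetronic acid oxygen then opens the epoxide at C12. Two rings and C11/C12 are gained in one operation. The demand is attack at the tertiary C12.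

10 to 7 (through 9 and 8): the acetyl group, the epoxide oxygen and the C15 hydroxyl are removed. Each is placed by the cis-fused lactone or by the C15 hydroxyl.

7 to 4 and 5 (through 6): C10–C15 and C13–C14 are cut (Diels–Alder). The cyclohexene with C10, C13 and C15 arises at once from an achiral dienol and an acrylate. The demand is absolute control by the chiral template.

4 to 1 and 2 (through 3): the C10=C11 double bond is cut (olefination), then the ester is reduced.

## Other disconnections considered

Alternative 1: the first idea. Cut C8–C16 and C9–O across an eleven-membered ring. In the forward sense methanol adds to C9 of the macrocyclic enone A1 and the C8 enolate closes transannularly onto C16 of the C2-acyl tetronate. A1 is a strained trans-cycloundecenone with an α-ketol next to the enone; it must be ring-closed late at high dilution, it can exist as slowly interconverting conformers, and the face of methanol attack at C9 rests on that conformation. The chosen plan makes the same C8–C16 bond through a five-membered closure and never builds a macrocycle.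

Alternative 2: cut C2–C3. In the forward sense the lactone enolate at C2 of the seco ester A2 is acylated by the C3 ester, closing the cyclooctane. An eight-membered Claisen closure is slow and reversible, and the strong base would eliminate methanol from C9 and scramble C8 and C4. A2 also still needs the C8–C16 bond at the quaternary C16, which conjugate addition cannot make because a tetronate without the C3 acyl group is a poor acceptor. The hardest bond is left unsolved.

Alternative 3: cut C6–C7. In the forward sense an intramolecular aldehyde–ketone acyloin (carbene-catalysed crossed benzoin) of the keto aldehyde A3 closes the cyclooctane and makes the tertiary ketol. Nothing in A3 controls the C6 configuration, eight-membered closures of this kind lack the bias of five- and six-membered ones, and a β-methoxy aldehyde under basic carbene conditions is prone to elimination. The quaternary C16 must again be built beforehand.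

Key step: step 19

Remarks on assumptions. (a) In step 3 it is assumed that (R)-BINOL gives lactone 7 as drawn; if the sense is the opposite, (S)-BINOL is used and nothing else changes. (b) The facial preference at C9 is derived from a hand-built model of the cage and decides whether 9S comes from hydride reduction (steps 16–17, chosen) or directly from the Grignard adduct (fallback to step 17). (c) 1,3-Diones are written as diketo tautomers. Locants C1–C16 in names are those defined above.

## Steps

Step 1
Reactants: 1 (E)-2-methylbut-2-enal; 2 triethyl phosphonoacetate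
Product: 3 ethyl (2E,4E)-4-methylhexa-2,4-dienoate
Conditions: NaH, THF, 0 °C to rt
Reagents that add atoms: none
Why: Horner–Wadsworth–Emmons olefination; the stabilised phosphonate anion should give the new C10=C11 bond E, and the E geometry of 1 is kept.

Step 2
Reactants: 3 ethyl (2E,4E)-4-methylhexa-2,4-dienoate
Product: 4 (2E,4E)-4-methylhexa-2,4-dien-1-ol
Conditions: DIBAL-H (2.2 equiv), CH2Cl2, −78 °C; Rochelle salt work-up
Reagents that add atoms: none
Why: 1,2-Reduction of a conjugated ester to the allylic alcohol; no stereocentre is formed.

Step 3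
Reactants: 4 (2E,4E)-4-methylhexa-2,4-dien-1-ol; 5 methyl acrylate
Product: 7 (3aS,6S,7aR)-5,6-dimethyl-3a,6,7,7a-tetrahydro-2-benzofuran-1(3H)-one (cis-fused lactone; C13 methyl cis to C9), via hydroxy ester cycloadduct 6 (not isolated)
Conditions: Me2Zn, (R)-BINOL, MeMgBr, CH2Cl2, 0 °C to rt; aq. NH4Cl
Reagents that add atoms: none
Why: Lewis-acid-templated Diels–Alder reaction: dienolate and acrylate are held on the Mg/Zn binaphtholate, which enforces bonding of C15 to C10 and the endo mode, so C9 and the ester are cis and lactonise. The E,E-diene puts the C13 methyl cis to C9, and the binaphthol fixes the absolute sense (remark a).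

Step 4
Reactants: 7 cis-fused lactone
Product: 8 (3aR,6S,7aS)-7a-hydroxy-5,6-dimethyl-3a,6,7,7a-tetrahydro-2-benzofuran-1(3H)-one
Conditions: KHMDS, THF, −78 °C; trans-2-(phenylsulfonyl)-3-phenyloxaziridine, −78 °C; aq. NH4Cl
Reagents that add atoms: trans-2-(phenylsulfonyl)-3-phenyloxaziridine, O=S(=O)(c1ccccc1)N1OC1c1ccccc1
Why: Enolate hydroxylation with a sulfonyloxaziridine; oxygen should enter at C15 on the face opposite C9, because only this keeps the lactone cis-fused.

Step 5
Reactants: 8 hydroxy lactone
Product: 9 C11–C12 epoxide of 8, epoxide oxygen cis to the C15 hydroxyl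
Conditions: VO(acac)2 (cat.), t-BuOOH, CH2Cl2, 0 °C to rt
Reagents that add atoms: tert-butyl hydroperoxide, CC(C)(C)OO
Why: Vanadium-catalysed hydroxyl-directed epoxidation; the homoallylic C15 hydroxyl should deliver oxygen to its own face of C11=C12, anti to C9 and to the C13 methyl.

Step 6
Reactants: 9 epoxy hydroxy lactone
Product: 10 C15 acetate of 9
Conditions: Ac2O, Et3N, DMAP, CH2Cl2, rt
Reagents that add atoms: acetic anhydride, CC(=O)OC(C)=O
Why: DMAP-catalysed acylation of the tertiary alcohol; it supplies C1 and C2.

Step 7
Reactants: 10 epoxy acetate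
Product: 12 tricyclic tetronate diol (2-oxabicyclo[2.2.2]octane fused to the C1/C2/C16/C15 tetronate; C10–CH2OH, C11–OH), via spirotetronic acid epoxide 11 (not isolated)
Conditions: LiHMDS (2.2 equiv), THF, −78 to 0 °C; aq. NH4Cl; then PPTS (cat.), CH2Cl2, rt
Reagents that add atoms: none
Why: Dieckmann condensation of the acetate enolate on the lactone carbonyl C16 gives the tetronic acid and frees C9–OH. The enolic oxygen on C16 then opens the epoxide at the tertiary C12 with inversion (acid-promoted, anti), which closes the oxabicyclo[2.2.2]octane and sets C12 and C11–OH.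

Step 8
Reactants: 12 tricyclic tetronate diol
Product: 13 C9,C11-bis(triethylsilyl) ether of 12
Conditions: TESOTf (2.5 equiv), 2,6-lutidine, CH2Cl2, −78 to 0 °C
Reagents that add atoms: triethylsilyl trifluoromethanesulfonate, CC[Si](CC)(CC)OS(=O)(=O)C(F)(F)F
Why: Standard silylation of both hydroxyls; the tetronate has no free OH.

Step 9
Reactants: 13 bis-TES ether
Product: 14 C9 aldehyde with C11–OTES
Conditions: (COCl)2, DMSO, CH2Cl2, −78 to −35 °C; Et3N, −78 to 0 °C
Reagents that add atoms: none
Why: Swern oxidation acts directly on a primary TES ether and leaves the secondary one, so the aldehyde forms without a separate deprotection; low temperature protects C10.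

Step 10
Reactants: 15 (2R,5R)-2-tert-butyl-5-methyl-1,3-dioxolan-4-one; 16 3-methylbut-3-en-2-one
Product: 18 (4S)-4-hydroxy-4,6-dimethylcyclohexane-1,3-dione (C6 carbinol of the target fixed; mixture at the methyl-bearing CH), via Michael adduct 17 (not isolated)
Conditions: LDA, THF, −78 °C; 16, DMPU, −78 °C; t-BuOK, −78 to 0 °C; aq. HCl
Reagents that add atoms: none
Why: Michael–Claisen annulation: the dioxolanone enolate is attacked trans to the tert-butyl group (self-regeneration of the stereocentre), which fixes C6. The methyl-ketone enolate is then acylated by the dioxolanone carbonyl with loss of pivalaldehyde; C4 is not controlled here.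

Step 11
Reactants: 18 (4S)-4-hydroxy-4,6-dimethylcyclohexane-1,3-dione
Product: 19 (6S)-3-(benzyloxy)-6-hydroxy-4,6-dimethylcyclohex-2-en-1-one (C4 epimers)
Conditions: BnOH, PPh3, DIAD, THF, 0 °C to rt
Reagents that add atoms: benzyl alcohol, OCc1ccccc1
Why: Mitsunobu O-alkylation of the acidic 1,3-dione; the oxygen next to the quaternary C6 is shielded, so benzyl should go on the oxygen next to C4, giving C3–OBn and C7=O.

Step 12
Reactants: 19 benzyl vinylogous ester
Product: 20 (6S)-3-(benzyloxy)-4,6-dimethyl-6-[(triethylsilyl)oxy]cyclohex-2-en-1-one (C4 epimers)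
Conditions: TESOTf, 2,6-lutidine, CH2Cl2, −78 to 0 °C
Reagents that add atoms: triethylsilyl trifluoromethanesulfonate, CC[Si](CC)(CC)OS(=O)(=O)C(F)(F)F
Why: Silylation of the tertiary α-ketol hydroxyl.

Step 13
Reactants: 20 silyl ether (C4 epimers)
Product: 21 (4S,6S)-3-(benzyloxy)-4,6-dimethyl-6-[(triethylsilyl)oxy]cyclohex-2-en-1-one
Conditions: t-BuOK (0.2 equiv), t-BuOH/THF, 0 °C to rt
Reagents that add atoms: none
Why: Reversible γ-deprotonation (extended enolate; C6 has no hydrogen) equilibrates C4. The 4S epimer can hold both methyls pseudo-equatorial with the silyloxy group pseudo-axial next to the carbonyl, whereas the 4R epimer needs a pseudo-axial methyl or a syn-diaxial Me/OSi contact, so 21 should be favoured; residual epimer is separated and recycled.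

Step 14
Reactants: 21 (4S,6S)-vinylogous ester
Product: 22 (4S,6S)-3-(benzyloxy)-2-iodo-4,6-dimethyl-6-[(triethylsilyl)oxy]cyclohex-2-en-1-one
Conditions: NIS, MeCN, 0 °C to rt, dark
Reagents that add atoms: N-iodosuccinimide, O=C1CCC(=O)N1I
Why: Electrophilic α-iodination of a β-alkoxy enone at its nucleophilic α-carbon (C8).

Step 15
Reactants: 22 α-iodo vinylogous ester; 14 C9 aldehyde
Product: 24 C9 carbinol linking C10 of the cage to C8 of the benzyloxy enone (C9 epimers), via α-magnesiated vinylogous ester 23 (not isolated)
Conditions: i-PrMgCl·LiCl, THF, −78 to −40 °C; LaCl3·2LiCl; 14, −78 to −20 °C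
Reagents that add atoms: none
Why: Iodine–magnesium exchange gives a vinyl Grignard reagent that is tolerated by the weakly electrophilic, hindered vinylogous ester carbonyl; lanthanum-assisted 1,2-addition to the aldehyde follows. The C9 configuration is irrelevant because step 16 erases it.

Step 16
Reactants: 24 C9 carbinol
Product: 25 C9 ketone (2-acyl-3-benzyloxy enone)
Conditions: Dess–Martin periodinane, pyridine, CH2Cl2, 0 °C to rt
Reagents that add atoms: none
Why: Buffered Dess–Martin oxidation of a hindered secondary alcohol; the TES ethers and the tetronate survive.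

Step 17
Reactants: 25 C9 ketone
Product: 26 (9S)-carbinol
Conditions: NaBH4, CeCl3·7H2O, MeOH/THF, −78 °C
Reagents that add atoms: none
Why: Luche 1,2-reduction; the twisted C9 acyl group should react before the hindered C7 carbonyl. Felkin–Anh control: hydride should arrive anti to the C10–C15 bond, the only trajectory not blocked by the tetronate ring and the lactone oxygen, with the C8 ring next to C10–H, which gives 9S.

Step 18
Reactants: 26 (9S)-carbinol
Product: 27 (9S)-methyl ether (photosubstrate)
Conditions: MeI, Ag2O, 4 Å MS, Et2O, 35 °C, dark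
Reagents that add atoms: iodomethane, CI
Why: Purdie methylation under neutral conditions, which avoids silyl migration from O11 and alkylation of the carbonyl oxygens; C9 is not touched.

Step 19
Reactants: 27 (9S)-methyl ether
Product: 28 cyclobutane photoadduct (new bonds C8–C16 and C2–C3)
Conditions: hν (350 nm, Pyrex), degassed MeCN (2 mM), 0 °C
Reagents that add atoms: none
Why: Excitation of the β-benzyloxy enone at 350 nm, where the tetronate is transparent, and intersystem crossing should give the enone triplet; its α-carbon C8 adds to C16 of the tetronate through a five-membered ring (rule of five), leaving a 1,4-biradical stabilised at C3 by the benzyloxy group and at C2 by the lactone carbonyl, and spin inversion with C3–C2 coupling closes the cyclobutane. The closest known reaction type is the intramolecular enone–alkene [2+2] photocycloaddition of vinylogous esters (first half of the de Mayo reaction), and tetronate double bonds are established [2+2] partners. The cyclopentane (C8, C9, C10, C15, C16) closes in the 5-exo sense and the cyclobutane by biradical recombination, which gives the straight bicyclo[3.2.0] unit; the crossed mode would need a six-membered first closure. C16 is set by the cage: the tether from C10 reaches only the face of the planar tetronate syn to C10, which is the target configuration. C8, C2 and C3 follow from the obligatory cis fusions of the four-membered ring with the lactone, the cyclopentane and the cyclohexanone; C8 and C3 are erased again in step 20 and C2 becomes sp2. C9, C4 and C6 are spectators. The step needs selective excitation (wavelength), straight regiochemistry (tether length and radical stabilisation) and a closure that outruns hydrogen abstraction from the benzylic CH2 (dilute, degassed solution).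

Step 20
Reactants: 28 cyclobutane photoadduct
Product: 31 target compound CNP0073200.1, via cyclobutanol 29 (not isolated), via bis-TES ether 30 (not isolated)
Conditions: H2 (1 atm), Pd/C, EtOAc, rt; filter; HF·pyridine, pyridine/THF, 0 °C to rt
Reagents that add atoms: none
Why: Hydrogenolysis unmasks cyclobutanol 29, a strained β-hydroxy ketone that should undergo retro-aldol cleavage of C3–C8 (both carbons fully substituted, the C7 enol as leaving group; de Mayo fragmentation), and C2–H/C3=O tautomerises to the chelated enol of 30. The C7 enol should ketonise at C8 on the face away from the new eight-membered ring, giving the cis-fused 5/8 system with C7 trans to the C9 methoxy group; buffered HF·pyridine then removes both TES ethers.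

## Compound list

1 | (E)-2-methylbut-2-enal | C/C=C(\C)C=O | starting material
2 | triethyl phosphonoacetate | CCOC(=O)CP(=O)(OCC)OCC | starting material
3 | ethyl (2E,4E)-4-methylhexa-2,4-dienoate | CCOC(=O)/C=C/C(C)=C/C | intermediate
4 | (2E,4E)-4-methylhexa-2,4-dien-1-ol | OC/C=C/C(C)=C/C | intermediate
5 | methyl acrylate | COC(=O)C=C | starting material
6 | methyl (1R,2S,5S)-2-(hydroxymethyl)-4,5-dimethylcyclohex-3-ene-1-carboxylate | OC[C@H]1C=C(C)[C@@H](C)C[C@H]1C(=O)OC | intermediate
7 | (3aS,6S,7aR)-5,6-dimethyl-3a,6,7,7a-tetrahydro-2-benzofuran-1(3H)-one | O=C1OC[C@H]2C=C(C)[C@@H](C)C[C@@H]12 | intermediate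
8 | (3aR,6S,7aS)-7a-hydroxy-5,6-dimethyl-3a,6,7,7a-tetrahydro-2-benzofuran-1(3H)-one | O=C1OC[C@H]2C=C(C)[C@@H](C)C[C@@]12O | intermediate
9 | C11–C12 epoxide of 8 (epoxide O cis to the C15 hydroxyl) | O=C1OC[C@H]2[C@@H]3O[C@]3(C)[C@@H](C)C[C@@]12O | intermediate
10 | C15 acetate of 9 | O=C1OC[C@H]2[C@@H]3O[C@]3(C)[C@@H](C)C[C@@]12OC(C)=O | intermediate
11 | spirotetronic acid epoxide (tetronic acid spiro at C15; C10–CH2OH; C11–C12 epoxide) | OC[C@H]1[C@@H]2O[C@]2(C)[C@@H](C)C[C@]13OC(=O)C=C3O | intermediate
12 | tricyclic tetronate diol (2-oxabicyclo[2.2.2]octane fused to the tetronate; C10–CH2OH, C11–OH) | OC[C@H]1[C@H](O)[C@@]2(C)OC3=CC(=O)O[C@@]13C[C@@H]2C | intermediate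
13 | C9,C11-bis(triethylsilyl) ether of 12 | CC[Si](CC)(CC)OC[C@H]1[C@H](O[Si](CC)(CC)CC)[C@@]2(C)OC3=CC(=O)O[C@@]13C[C@@H]2C | intermediate
14 | C9 aldehyde of the cage with C11–OTES | O=C[C@H]1[C@H](O[Si](CC)(CC)CC)[C@@]2(C)OC3=CC(=O)O[C@@]13C[C@@H]2C | intermediate
15 | (2R,5R)-2-tert-butyl-5-methyl-1,3-dioxolan-4-one (acetal of (R)-lactic acid and pivalaldehyde) | C[C@H]1O[C@@H](C(C)(C)C)OC1=O | starting material
16 | 3-methylbut-3-en-2-one | CC(=O)C(C)=C | starting material
17 | (2R,5S)-2-tert-butyl-5-methyl-5-(2-methyl-3-oxobutyl)-1,3-dioxolan-4-one (side-chain epimers) | CC(=O)C(C)C[C@]1(C)O[C@@H](C(C)(C)C)OC1=O | intermediate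
18 | (4S)-4-hydroxy-4,6-dimethylcyclohexane-1,3-dione (C6 epimers; diketo tautomer) | C[C@]1(O)CC(C)C(=O)CC1=O | intermediate
19 | (6S)-3-(benzyloxy)-6-hydroxy-4,6-dimethylcyclohex-2-en-1-one (C4 epimers) | C[C@]1(O)CC(C)C(OCc2ccccc2)=CC1=O | intermediate
20 | (6S)-3-(benzyloxy)-4,6-dimethyl-6-[(triethylsilyl)oxy]cyclohex-2-en-1-one (C4 epimers) | CC[Si](CC)(CC)O[C@@]1(C)CC(C)C(OCc2ccccc2)=CC1=O | intermediate
21 | (4S,6S)-3-(benzyloxy)-4,6-dimethyl-6-[(triethylsilyl)oxy]cyclohex-2-en-1-one | CC[Si](CC)(CC)O[C@@]1(C)C[C@H](C)C(OCc2ccccc2)=CC1=O | intermediate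
22 | (4S,6S)-3-(benzyloxy)-2-iodo-4,6-dimethyl-6-[(triethylsilyl)oxy]cyclohex-2-en-1-one | CC[Si](CC)(CC)O[C@@]1(C)C[C@H](C)C(OCc2ccccc2)=C(I)C1=O | intermediate
23 | 2-(chloromagnesio) derivative of 21 | CC[Si](CC)(CC)O[C@@]1(C)C[C@H](C)C(OCc2ccccc2)=C([Mg]Cl)C1=O | intermediate
24 | C9 carbinol joining C10 of the cage and C8 of the benzyloxy enone (C9 epimers) | OC(C1=C(OCc2ccccc2)[C@@H](C)C[C@](C)(O[Si](CC)(CC)CC)C1=O)[C@H]3[C@H](O[Si](CC)(CC)CC)[C@@]4(C)OC5=CC(=O)O[C@@]35C[C@@H]4C | intermediate
25 | C9 ketone | O=C(C1=C(OCc2ccccc2)[C@@H](C)C[C@](C)(O[Si](CC)(CC)CC)C1=O)[C@H]3[C@H](O[Si](CC)(CC)CC)[C@@]4(C)OC5=CC(=O)O[C@@]35C[C@@H]4C | intermediate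
26 | (9S)-carbinol | O[C@H](C1=C(OCc2ccccc2)[C@@H](C)C[C@](C)(O[Si](CC)(CC)CC)C1=O)[C@H]3[C@H](O[Si](CC)(CC)CC)[C@@]4(C)OC5=CC(=O)O[C@@]35C[C@@H]4C | intermediate
27 | (9S)-methyl ether (photosubstrate) | CO[C@H](C1=C(OCc2ccccc2)[C@@H](C)C[C@](C)(O[Si](CC)(CC)CC)C1=O)[C@H]3[C@H](O[Si](CC)(CC)CC)[C@@]4(C)OC5=CC(=O)O[C@@]35C[C@@H]4C | intermediate
28 | cyclobutane photoadduct (C2–C3–C8–C16 ring; C3–OBn; six-membered ring on the face of the cyclobutane opposite the lactone and cyclopentane) | CO[C@H]1[C@H]2[C@H](O[Si](CC)(CC)CC)[C@@]3(C)O[C@@]45[C@@H]([C@@]6(OCc7ccccc7)[C@@H](C)C[C@](C)(O[Si](CC)(CC)CC)C(=O)[C@@]146)C(=O)O[C@@]25C[C@@H]3C | intermediate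
29 | cyclobutanol (C3–OH) from 28 | CO[C@H]1[C@H]2[C@H](O[Si](CC)(CC)CC)[C@@]3(C)O[C@@]45[C@@H]([C@@]6(O)[C@@H](C)C[C@](C)(O[Si](CC)(CC)CC)C(=O)[C@@]146)C(=O)O[C@@]25C[C@@H]3C | intermediate
30 | C6,C11-bis(triethylsilyl) ether of the target | CO[C@H]1[C@H]2[C@H](O[Si](CC)(CC)CC)[C@@]3(C)O[C@@]45/C(=C(/O)[C@@H](C)C[C@](C)(O[Si](CC)(CC)CC)C(=O)[C@H]14)C(=O)O[C@@]25C[C@@H]3C | intermediate
31 | CNP0073200.1 | CO[C@H]1[C@H]2[C@H](O)[C@@]3(C)O[C@@]45/C(=C(/O)[C@@H](C)C[C@](C)(O)C(=O)[C@H]14)C(=O)O[C@@]25C[C@@H]3C | target

## Step count and least certain steps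

Total: 20 steps. Longest linear sequence: 15 steps (steps 1–9, then 15–20); the carbocycle 22 is made in 5 steps (10–14).

Step 19 (key). The photocycloaddition may be inefficient: the C2/C3 biradical can revert to 27, the benzylic CH2 can be attacked by the excited enone, and the cis contact between the C9 methoxy group and C7 raises the barrier to closure. Fallback: the classical de Mayo substrate. Hydrogenolysis of 27 (H2, Pd/C, EtOAc) gives the free 2-substituted cyclohexane-1,3-dione enol F1, which is irradiated at once at 350 nm and −20 °C. The cyclobutanol 29 then forms and fragments in the same flask. The fallback sets out from 27 and comes back at 30.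

Step 20. Hydrogenolysis of the hindered tertiary benzyl ether may be slow. Fragmentation may be diverted by loss of methanol from C9 at the C7 enol stage, or by cleavage toward the lactone. Fallback: 29 is isolated after hydrogenolysis and opened through its alkoxy radical (photocatalytic proton-coupled electron transfer or cerium ligand-to-metal charge transfer, thiol as hydrogen donor). β-Scission gives the tertiary α-keto radical at C8, which is reduced to C8–H without an enolate. The fallback sets out from 29 and comes back at 30.

Step 17. Facial selectivity at C9 may be poor or reversed, and conjugate reduction at C3 with loss of benzyl alcohol may compete. Fallback: addition in step 15 and reduction in step 17 follow the same facial preference and give opposite C9 epimers. If hydride gives mainly 9R, the major carbinol of 24 is 9S and is methylated directly under the conditions of step 18. The fallback sets out from 24 and comes back at 27.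

Step 13. The thermodynamic preference at C4 may be too small or reversed. Fallback: kinetic alkylation instead of equilibration. 15 and methyl vinyl ketone under the conditions of step 10 give the Michael adduct (2R,5S)-2-tert-butyl-5-methyl-5-(3-oxobutyl)-1,3-dioxolan-4-one F2 and then (S)-4-hydroxy-4-methylcyclohexane-1,3-dione F3. Mitsunobu benzylation gives (S)-3-(benzyloxy)-6-hydroxy-6-methylcyclohex-2-en-1-one F4, and silylation gives (S)-3-(benzyloxy)-6-methyl-6-[(triethylsilyl)oxy]cyclohex-2-en-1-one F5. The extended enolate (LDA, THF, −78 °C) is methylated with MeI at C4 anti to the pseudo-axial silyloxy group. The fallback sets out from 15 and comes back at 21.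

Step 15. The exchange may be incomplete, or the basic vinyl Grignard reagent may enolise the hindered aldehyde and scramble C10. Fallback: Nozaki–Hiyama–Kishi coupling of 22 with 14 (CrCl2, NiCl2 cat., DMSO), in which a non-basic vinylchromium species adds. The fallback sets out from 22 and 14 and comes back at 24.

Step 10. The hindered lithium enolate may add 1,2 to the enone, or the enone may polymerise. Fallback: alkylation, the best-behaved reaction of this enolate. 15 with LDA and (E)-1-bromo-2-methylbut-2-ene gives (2R,5S)-2-tert-butyl-5-methyl-5-[(E)-2-methylbut-2-enyl]-1,3-dioxolan-4-one F6. Hydroboration–oxidation (BH3·SMe2, then H2O2/NaOH) gives (2R,5S)-2-tert-butyl-5-(3-hydroxy-2-methylbutyl)-5-methyl-1,3-dioxolan-4-one F7, and Dess–Martin oxidation gives 17, which is cyclised with t-BuOK. The fallback sets out from 15 and comes back at 17.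

## Further compounds

F1 | step 19 | free 1,3-dione enol corresponding to 27 (C3–OH in place of C3–OBn) | CO[C@H](C1=C(O)[C@@H](C)C[C@](C)(O[Si](CC)(CC)CC)C1=O)[C@H]3[C@H](O[Si](CC)(CC)CC)[C@@]4(C)OC5=CC(=O)O[C@@]35C[C@@H]4C
F0 | step 20 | none | none
F0 | step 17 | none | none
F2 | step 13 | (2R,5S)-2-tert-butyl-5-methyl-5-(3-oxobutyl)-1,3-dioxolan-4-one | CC(=O)CC[C@]1(C)O[C@@H](C(C)(C)C)OC1=O
F3 | step 13 | (S)-4-hydroxy-4-methylcyclohexane-1,3-dione | C[C@]1(O)CCC(=O)CC1=O
F4 | step 13 | (S)-3-(benzyloxy)-6-hydroxy-6-methylcyclohex-2-en-1-one | C[C@]1(O)CCC(OCc2ccccc2)=CC1=O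
F5 | step 13 | (S)-3-(benzyloxy)-6-methyl-6-[(triethylsilyl)oxy]cyclohex-2-en-1-one | CC[Si](CC)(CC)O[C@@]1(C)CCC(OCc2ccccc2)=CC1=O
F0 | step 15 | none | none
F6 | step 10 | (2R,5S)-2-tert-butyl-5-methyl-5-[(E)-2-methylbut-2-enyl]-1,3-dioxolan-4-one | C/C=C(\C)C[C@]1(C)O[C@@H](C(C)(C)C)OC1=O
F7 | step 10 | (2R,5S)-2-tert-butyl-5-(3-hydroxy-2-methylbutyl)-5-methyl-1,3-dioxolan-4-one (side-chain diastereomers) | CC(O)C(C)C[C@]1(C)O[C@@H](C(C)(C)C)OC1=O
A1 | alternative 1 | eleven-membered macrocyclic enone (C7 ketone, E-C8=C9, C2-acyl tetronate, C6 ketol) | O=C5/C=C/[C@H]1[C@H](O)[C@@]2(C)OC3=C(C(=O)O[C@@]13C[C@@H]2C)C(=O)[C@@H](C)C[C@]5(C)O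
A2 | alternative 2 | seco methyl ester (C2–C3 bond open; C3 as CO2Me, C2 as lactone CH2) | CO[C@H]1[C@H]2[C@H](O)[C@@]3(C)O[C@@]4(CC(=O)O[C@@]24C[C@@H]3C)[C@@H]1C(=O)[C@@](C)(O)C[C@H](C)C(=O)OC
A3 | alternative 3 | seco keto aldehyde (C6–C7 bond open; C7 aldehyde on C8, C6 methyl ketone) | CO[C@H]1[C@H]2[C@H](O)[C@@]3(C)O[C@@]4(/C(=C(/O)[C@@H](C)CC(C)=O)C(=O)O[C@@]24C[C@@H]3C)[C@@H]1C=O
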